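With the chain numbered C1 (alkyne CH) to C15 (CH3), the fused bis-oxolane carries one ring oxygen on each ring-fusion carbon, cis to each other (C9–O in the bromopropyl ring B, C10–O in the enol-ether ring A): the imprint of a cis-epoxide opened at C9 and enlarged at C10. The key step exposes an acyclic cis-alkynyl oxirane bearing a C12 hydroxyl to a gold catalyst: the hydroxyl opens the oxirane at propargylic C9 (closing ring B with inversion) and the released oxygen adds to the alkyne, inserting C8 and C7 into the former O–C9 bond, so the oxirane grows into ring A. Enol-ether bromination with allylic transposition then installs C8–Br and the (Z)-alkylidene.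

Key step: step 10

Remark: compounds 3, 7 and 9 and all catalysts are taken as commercial; locants C1–C15 are the chain numbering above, ring A = O/C7/C8/C9/C10, ring B = O/C9/C10/C11/C12.

Step 1
Reactants: 1 butanal
Product: 2 (S)-2-bromobutanal
Conditions: 4,4-dibromo-2,6-di-tert-butylcyclohexa-2,5-dienone, trans-2,5-diphenylpyrrolidine (20 mol%, the enantiomer that gives the 2S bromide), PhCO2H (20 mol%), CH2Cl2/pentane, −40 °C; cold silica plug, solution used at once
Reagents that add atoms: 4,4-dibromo-2,6-di-tert-butylcyclohexa-2,5-dienone, O=C1C(C(C)(C)C)=CC(Br)(Br)C=C1C(C)(C)C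
Why: Organocatalytic α-bromination of an aldehyde by enamine catalysis, in which the C2-symmetric amine shields one enamine face so that bromine transfer should set the future C13 centre as S.

Step 2
Reactants: 2 (S)-2-bromobutanal; 3 allenylboronic acid pinacol ester
Product: 4 (4R,5S)-5-bromohept-1-yn-4-ol
Conditions: (PhO)2P(O)OH (5 mol%), toluene, 4 Å MS, −30 → 0 °C; aq. NaHCO3
Reagents that add atoms: none
Why: Acid-accelerated allenylboration (SE2′ propargylation) through a closed six-membered transition state in which the Cornforth arrangement of the α-C–Br dipole should direct attack to the face that gives the anti bromohydrin, setting C12 as R.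

Step 3
Reactants: 4 (4R,5S)-5-bromohept-1-yn-4-ol
Product: 5 (4R,5S)-5-bromo-1-iodohept-1-yn-4-ol
Conditions: NIS, AgNO3 (10 mol%), acetone, rt, dark
Reagents that add atoms: N-iodosuccinimide, O=C1CCC(=O)N1I
Why: Silver-catalysed electrophilic iodination of the terminal alkyne C–H, which leaves the hydroxyl and the secondary bromide untouched.

Step 4
Reactants: 5 (4R,5S)-5-bromo-1-iodohept-1-yn-4-ol
Product: 6 (1Z,4R,5S)-5-bromo-1-iodohept-1-en-4-ol
Conditions: 2-nitrobenzenesulfonylhydrazide, Et3N, THF/i-PrOH, rt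
Reagents that add atoms: none
Why: Diimide reduction delivers H2 to the iodoalkyne in a concerted syn fashion and should give the (Z)-iodoalkene without hydrogenolysis of C–I or C–Br.

Step 5
Reactants: 7 5-(trimethylsilyl)pent-4-yn-1-ol
Product: 8 5-(trimethylsilyl)pent-4-ynal
Conditions: Dess–Martin periodinane, CH2Cl2, 0 °C → rt
Reagents that add atoms: none
Why: Dess–Martin oxidation of a primary alcohol stops at the aldehyde and tolerates the silyl alkyne.

Step 6
Reactants: 8 5-(trimethylsilyl)pent-4-ynal; 9 1,3-bis(triisopropylsilyl)prop-1-yne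
Product: 11 (Z)-triisopropyl[9-(trimethylsilyl)non-3-ene-1,8-diyn-1-yl]silane, via lithiated propyne 10 (not isolated)
Conditions: 9, n-BuLi, THF, −20 °C; then 8, −78 °C → rt; aqueous work-up
Reagents that add atoms: none
Why: Peterson olefination in which the bulky α-silyl propargyl-lithium adds to the aldehyde and syn elimination of lithium triisopropylsilanolate should give the (Z)-enyne (C3=C4).

Step 7
Reactants: 11 (Z)-triisopropyl[9-(trimethylsilyl)non-3-ene-1,8-diyn-1-yl]silane
Product: 12 (Z)-triisopropyl(non-3-ene-1,8-diyn-1-yl)silane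
Conditions: K2CO3 (cat.), MeOH, rt
Reagents that add atoms: none
Why: Base-catalysed methanolysis cleaves the C(sp)–SiMe3 bond much faster than the hindered C(sp)–Si(i-Pr)3 bond, so only the C8 alkyne is released.

Step 8
Reactants: 6 (1Z,4R,5S)-5-bromo-1-iodohept-1-en-4-ol; 12 (Z)-triisopropyl(non-3-ene-1,8-diyn-1-yl)silane
Product: 13 (3S,4R,6Z,12Z)-3-bromo-15-(triisopropylsilyl)pentadeca-6,12-dien-8,14-diyn-4-ol
Conditions: Pd(PPh3)4 (5 mol%), CuI (10 mol%), i-Pr2NH, THF, rt
Reagents that add atoms: none
Why: Sonogashira coupling forms the C8–C9 bond with retention of the (Z)-iodoalkene geometry and tolerates the free hydroxyl and the alkyl bromide at room temperature.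

Step 9
Reactants: 13 (3S,4R,6Z,12Z)-3-bromo-15-(triisopropylsilyl)pentadeca-6,12-dien-8,14-diyn-4-ol
Product: 14 (2R,3S)-3-bromo-1-{(2S,3R)-3-[(5Z)-8-(triisopropylsilyl)oct-5-ene-1,7-diyn-1-yl]oxiran-2-yl}pentan-2-ol
Conditions: VO(acac)2 (5 mol%), t-BuOOH (decane), CH2Cl2, 0 °C → rt; filtration through basic alumina
Reagents that add atoms: tert-butyl hydroperoxide, CC(C)(C)OO
Why: Hydroxyl-directed vanadium-catalysed epoxidation of a (Z)-homoallylic alcohol, in which the vanadate ester delivers oxygen through a chair-like transition state with the bromopropyl group equatorial, so that only C9=C10 reacts and the cis-epoxide should form with its C10–O bond syn to the C12 hydroxyl (9R,10S).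

Step 10
Reactants: 14 (2R,3S)-3-bromo-1-{(2S,3R)-3-[(5Z)-8-(triisopropylsilyl)oct-5-ene-1,7-diyn-1-yl]oxiran-2-yl}pentan-2-ol
Product: 16 (3aS,5R,6aS)-5-[(1S)-1-bromopropyl]-2-[(3Z)-6-(triisopropylsilyl)hex-3-en-5-yn-1-yl]-3a,5,6,6a-tetrahydrofuro[3,2-b]furan, via alkynyl oxolanol 15 (not isolated)
Conditions: Ph3PAuNTf2 (5 mol%), 2,6-di-tert-butyl-4-methylpyridine (10 mol%), CH2Cl2, 4 Å MS, −20 → 0 °C; Et3N quench
Reagents that add atoms: none
Why: The gold(I) cation first activates the oxirane as a Lewis acid, and the C12 hydroxyl attacks the propargylic carbon C9 from the rear (endo-mode five-ring epoxide opening, closing ring B) to give the alkynyl oxolanol 15 in which the liberated C10 oxygen is cis to the alkyne; the same catalyst then activates C7≡C8 for anti-oxyauration by that oxygen (5-endo-dig, closing ring A) and protodeauration. In the net change the oxirane O–C10 bond is kept and C8–C7 is inserted into the former O–C9 bond, a ring expansion of the three-membered ring by two atoms. The closest known reactions are the gold-catalysed rearrangement of alkynyl oxiranes to furans in the presence of alcohols, which follows the same nucleophile-first sequence, and the acid-mediated endo cyclisation of 3,4-epoxy-5-alkyn-1-ols to 2-alkynyl-oxolan-3-ols. The one stereocentre that changes, C9, is set by SN2 inversion, so the cis-epoxide geometry translates into the cis ring fusion and the 9R,10S epoxide of 14 into the 2,5-trans ring B. The step needs opening at C9 and not at C10, which the alkyne secures by stabilising positive charge at the propargylic carbon while attack at C10 would be a strained 4-exo closure. It also needs the 3-alkoxy-2,3-dihydrofuran to survive without ionising the C9–O bond and aromatising to a furan, which the cold, aprotic, base-buffered conditions and the amine quench are meant to secure.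

Step 11
Reactants: 16 (3aS,5R,6aS)-5-[(1S)-1-bromopropyl]-2-[(3Z)-6-(triisopropylsilyl)hex-3-en-5-yn-1-yl]-3a,5,6,6a-tetrahydrofuro[3,2-b]furan
Product: 17 (3aS,5R,6aS)-5-[(1S)-1-bromopropyl]-2-[(3Z)-hex-3-en-5-yn-1-yl]-3a,5,6,6a-tetrahydrofuro[3,2-b]furan
Conditions: TBAF, THF, 0 °C
Reagents that add atoms: none
Why: Fluoride-induced protodesilylation of the alkynylsilane, under which the base-stable enol ether and the β-alkoxy bromide should survive.

Step 12
Reactants: 17 (3aS,5R,6aS)-5-[(1S)-1-bromopropyl]-2-[(3Z)-hex-3-en-5-yn-1-yl]-3a,5,6,6a-tetrahydrofuro[3,2-b]furan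
Product: 18 (2Z,3S,3aR,5R,6aS)-3-bromo-5-[(1S)-1-bromopropyl]-2-[(3Z)-hex-3-en-5-yn-1-ylidene]hexahydrofuro[3,2-b]furan (target)
Conditions: NBS, 4 Å MS, CH2Cl2, −78 → −40 °C
Reagents that add atoms: N-bromosuccinimide, O=C1CCC(=O)N1Br
Why: Allylic bromination of an enol ether by addition–elimination (as in the NBS conversion of 2-methoxypropene into 2-methoxyallyl bromide), in which bromine should add to C8 from the convex face anti to the C9 ring oxygen (C8 = S) and the α-bromo oxocarbenium ion should lose a C6 proton to succinimide anion, with allylic 1,3-strain against the C8–Br bond placing C5 syn to the ring oxygen to give the (Z)-enol ether.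

Compound list
1 | butanal | CCCC=O | starting material
2 | (S)-2-bromobutanal | O=C[C@@H](Br)CC | intermediate
3 | allenylboronic acid pinacol ester (4,4,5,5-tetramethyl-2-(propa-1,2-dien-1-yl)-1,3,2-dioxaborolane) | C=C=CB1OC(C)(C)C(C)(C)O1 | starting material
4 | (4R,5S)-5-bromohept-1-yn-4-ol | C#CC[C@@H](O)[C@@H](Br)CC | intermediate
5 | (4R,5S)-5-bromo-1-iodohept-1-yn-4-ol | IC#CC[C@@H](O)[C@@H](Br)CC | intermediate
6 | (1Z,4R,5S)-5-bromo-1-iodohept-1-en-4-ol | I/C=C\C[C@@H](O)[C@@H](Br)CC | intermediate
7 | 5-(trimethylsilyl)pent-4-yn-1-ol | C[Si](C)(C)C#CCCCO | starting material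
8 | 5-(trimethylsilyl)pent-4-ynal | C[Si](C)(C)C#CCCC=O | intermediate
9 | 1,3-bis(triisopropylsilyl)prop-1-yne | CC(C)[Si](C(C)C)(C(C)C)C#CC[Si](C(C)C)(C(C)C)C(C)C | starting material
10 | [1,3-bis(triisopropylsilyl)prop-2-yn-1-yl]lithium | CC(C)[Si](C(C)C)(C(C)C)C#CC([Li])[Si](C(C)C)(C(C)C)C(C)C | intermediate (not isolated)
11 | (Z)-triisopropyl[9-(trimethylsilyl)non-3-ene-1,8-diyn-1-yl]silane | CC(C)[Si](C(C)C)(C(C)C)C#C/C=C\CCC#C[Si](C)(C)C | intermediate
12 | (Z)-triisopropyl(non-3-ene-1,8-diyn-1-yl)silane | CC(C)[Si](C(C)C)(C(C)C)C#C/C=C\CCC#C | intermediate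
13 | (3S,4R,6Z,12Z)-3-bromo-15-(triisopropylsilyl)pentadeca-6,12-dien-8,14-diyn-4-ol | CC(C)[Si](C(C)C)(C(C)C)C#C/C=C\CCC#C/C=C\C[C@@H](O)[C@@H](Br)CC | intermediate
14 | (2R,3S)-3-bromo-1-{(2S,3R)-3-[(5Z)-8-(triisopropylsilyl)oct-5-ene-1,7-diyn-1-yl]oxiran-2-yl}pentan-2-ol (cis-epoxide) | CC(C)[Si](C(C)C)(C(C)C)C#C/C=C\CCC#C[C@H]1O[C@H]1C[C@@H](O)[C@@H](Br)CC | intermediate
15 | (2S,3S,5R)-5-[(1S)-1-bromopropyl]-2-[(5Z)-8-(triisopropylsilyl)oct-5-ene-1,7-diyn-1-yl]oxolan-3-ol | CC(C)[Si](C(C)C)(C(C)C)C#C/C=C\CCC#C[C@@H]1O[C@@H]([C@@H](Br)CC)C[C@@H]1O | intermediate (not isolated)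
16 | (3aS,5R,6aS)-5-[(1S)-1-bromopropyl]-2-[(3Z)-6-(triisopropylsilyl)hex-3-en-5-yn-1-yl]-3a,5,6,6a-tetrahydrofuro[3,2-b]furan | CC(C)[Si](C(C)C)(C(C)C)C#C/C=C\CCC1O[C@H]2C[C@H]([C@@H](Br)CC)O[C@H]2C=1 | intermediate
17 | (3aS,5R,6aS)-5-[(1S)-1-bromopropyl]-2-[(3Z)-hex-3-en-5-yn-1-yl]-3a,5,6,6a-tetrahydrofuro[3,2-b]furan | C#C/C=C\CCC1O[C@H]2C[C@H]([C@@H](Br)CC)O[C@H]2C=1 | intermediate
18 | (2Z,3S,3aR,5R,6aS)-3-bromo-5-[(1S)-1-bromopropyl]-2-[(3Z)-hex-3-en-5-yn-1-ylidene]hexahydrofuro[3,2-b]furan | C#C/C=C\C/C=C1\O[C@H]2C[C@H]([C@@H](Br)CC)O[C@H]2[C@@H]1Br | target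

Total step count: 12. Longest linear sequence: 9 steps (steps 1–4 and 8–12, from butanal); steps 5–7 make the alkyne partner 12.

Steps most likely to fail

1. Step 10. The cascade may overshoot: the allylic C9–O bond of the 3-alkoxy-2,3-dihydrofuran can ionise under gold or adventitious acid, and the ring system then aromatises to a 2,5-disubstituted furan. Gold may also add the C12 hydroxyl to the alkyne before the oxirane is opened. The fallback sets out from 14 and separates the two events without a π-acid. Catalytic BF3·OEt2 in CH2Cl2 at −78 °C should give the alkynyl oxolanol 15, now isolated. Iodine and NaHCO3 in MeCN at 0 °C should then close ring A by 5-endo-dig iodocyclisation under basic conditions, giving (3aR,5R,6aS)-5-[(1S)-1-bromopropyl]-3-iodo-2-[(3Z)-6-(triisopropylsilyl)hex-3-en-5-yn-1-yl]-3a,5,6,6a-tetrahydrofuro[3,2-b]furan F1. Palladium-catalysed formate reduction (Pd(PPh3)4, HCO2H, Et3N, DMF, rt) should remove the vinylic iodine and return to the route at 16.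

2. Step 12. After bromine transfer to C8, the oxocarbenium ion may lose the C8 proton instead of a C6 proton, which would give the endocyclic 3-bromo enol ether, or it may be captured by succinimide. The fallback sets out from 17. NBS in MeOH/CH2Cl2 with 2,6-lutidine at −78 °C should give, by trans bromo-alkoxylation, the bromo methyl ketal (3S,3aR,5R,6aS)-3-bromo-5-[(1S)-1-bromopropyl]-2-[(3Z)-hex-3-en-5-yn-1-yl]-2-methoxyhexahydrofuro[3,2-b]furan F2 (either C2 epimer serves). TMSOTf and i-Pr2NEt in CH2Cl2 at −20 °C should then eliminate methanol, the bulky amine removing the less hindered C6 proton, and arrive at 18.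

3. Step 1. The α-bromo aldehyde 2 may enolise before or during the allenylboration, which erodes the C13 configuration, and the Cornforth preference at C12 in step 2 may be incomplete. The fallback sets out from commercial (E)-pent-2-en-1-ol and takes both centres from a Sharpless epoxidation. Epoxidation with D-(−)-diethyl tartrate, Ti(Oi-Pr)4 and t-BuOOH should give [(2R,3R)-3-ethyloxiran-2-yl]methanol F3. Br2/Ti(Oi-Pr)4 should open it at C3 with inversion to (2R,3S)-3-bromopentane-1,2-diol F4. Mitsunobu cyclodehydration (PPh3, DIAD) should close the terminal epoxide (2R)-2-[(1S)-1-bromopropyl]oxirane F5. Lithium (trimethylsilyl)acetylide with BF3·OEt2 at −78 °C should open F5 at its CH2 terminus to (4R,5S)-5-bromo-1-(trimethylsilyl)hept-1-yn-4-ol F6. NIS with catalytic AgNO3 should exchange silicon for iodine and rejoin the route at 5.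

Further compounds
F1 | step 10 | (3aR,5R,6aS)-5-[(1S)-1-bromopropyl]-3-iodo-2-[(3Z)-6-(triisopropylsilyl)hex-3-en-5-yn-1-yl]-3a,5,6,6a-tetrahydrofuro[3,2-b]furan | CC(C)[Si](C(C)C)(C(C)C)C#C/C=C\CCC1O[C@H]2C[C@H]([C@@H](Br)CC)O[C@H]2C=1I
F2 | step 12 | (3S,3aR,5R,6aS)-3-bromo-5-[(1S)-1-bromopropyl]-2-[(3Z)-hex-3-en-5-yn-1-yl]-2-methoxyhexahydrofuro[3,2-b]furan (C2 configuration not defined) | C#C/C=C\CCC1(OC)O[C@H]2C[C@H]([C@@H](Br)CC)O[C@H]2[C@@H]1Br
F3 | step 1 | [(2R,3R)-3-ethyloxiran-2-yl]methanol | OC[C@H]1O[C@@H]1CC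
F4 | step 1 | (2R,3S)-3-bromopentane-1,2-diol | OC[C@@H](O)[C@@H](Br)CC
F5 | step 1 | (2R)-2-[(1S)-1-bromopropyl]oxirane | C1O[C@H]1[C@@H](Br)CC
F6 | step 1 | (4R,5S)-5-bromo-1-(trimethylsilyl)hept-1-yn-4-ol | C[Si](C)(C)C#CC[C@@H](O)[C@@H](Br)CC
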